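## Structural features

The target is a 2H-chromene: benzene ring A (C4a, C5–C8, C8a) fused to pyran ring B (O1, C2, C3=C4). C6 carries a ketone that continues through an E-enone to the 4-hydroxyphenyl ring C, so ring A is also the acyl-bearing ring of a 2′-hydroxychalcone. Ring A is oxygenated at C5, C8 and C8a; the C5 and C8 hydroxyls are para to each other (a hydroquinone), C5–OH is hydrogen-bonded to the ketone, and C7 is the only ring A carbon with a hydrogen. The single stereocentre is C2 (S), a fully substituted carbon bonded to O1, the C3=C4 alkene, a methyl group and a 4-hydroxy-4-methylpentyl chain ending in a tertiary carbinol; no neighbouring stereocentre can relay information. Fragile elements are the hydroquinone (air oxidation), the 2′-hydroxychalcone (conjugate addition, flavanone closure in acid or base), the chromene (acid-sensitive, and able to open photochemically to an o-quinone methide, which would erase C2) and the tertiary alcohol (dehydration, solvolysis). The real difficulty is the enantioselective construction of C2, whose carbon substituents differ only as methyl versus primary alkyl, followed by regiocontrolled acylation at C6 and a deprotection the finished molecule survives. The key step reads C4 as a former aryl aldehyde carbon, C3 as the γ-methyl and C2 as the β-carbon of a β-methyl enal, O1 as the phenol oxygen of a salicylaldehyde, and the C2 methyl as what remains of the enal α-carbon once its carbonyl carbon is excised.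

## Logic of the disconnections

28 ⇒ 27. Cut: the three aryl O–CH2OMe bonds and the O–Si bond. Reason: hydroquinone, 2′-hydroxychalcone and tertiary carbinol stay masked until the last operation. Gain: 27 cannot oxidise or close to a flavanone, and all four masks fall to one reagent. Demand: an acid mild enough for chromene, enone and carbinol.

27 ⇒ 19 + 24. Cut: the C6–C(=O) bond. Reason: this is the most convergent cut, separating the chiral chromene from the complete enone and ring C; C6 becomes an aryl anion (25, by bromine–lithium exchange on 19) and the carbonyl arrives as an N-methoxy-N-methyl amide. Gain: no formylation, methyl addition, oxidation and aldol sequence. Demand: a regiodefined C6 halide and carbonyl addition in preference to conjugate addition (26 as the held intermediate).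

24 ⇒ 21 + 22, and 21 ⇒ 20. Cut: the enone Cα=Cβ bond (phosphonate olefination through 23) and the O–CH2OMe bond. Gain: two commercial pieces. Demand: E selectivity.

19 ⇒ 17 ⇒ 16. Cut: the C3=C4 π bond back to a C4–O bond (18 as its activated form), then C6–Br back to C6–H. Reason: the C4 oxygen is what the key step leaves behind, and bromination is placed before the alkene exists and after the rhodium step. Demand: bromination para to O1 and not at C7; elimination under conditions that spare the acetals and silyl ether.

16 ⇒ 15. Cut (in reverse, an addition): the C2 methyl is extended by one carbonyl carbon to a CH2–CHO arm (14), tied to the cis C4 hydroxyl as lactol 15. Reason: this turns the methyl/alkyl differentiation into an aldehyde arm that is part of an enal. Demand: clean extrusion of CO from a lactol without loss of C2 configuration.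

15 ⇒ 13 + 5. Cut: C3–C4 and O1–C2, with the lactol C–O bond. Gain: two achiral building blocks and the whole side chain in one piece. Demand: γ-selective reaction of the enal through its methyl group and face selectivity at a β,β-disubstituted iminium ion.

13 ⇒ 11 ⇒ 8 ⇒ 6. Cut: the aryl–CHO bond ortho to the free phenol (12 in the flask), then the phenolic C–O bond (through 9 and 10), then the two O–CH2OMe bonds (through 7). Reason: the free hydroxyl of 11 steers formylation to its only open ortho position, and all four ring positions of 8 are equivalent, so the first metalation needs no selectivity. Demand: formylation at a carbon flanked by two oxygens.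

5 ⇒ 4 ⇒ 3 ⇒ 2 ⇒ 1. Cut: O–Si; the aldehyde oxidation level; the C7–O bond of the carbinol (from an epoxide) together with the ester; the epoxide oxygen. Reason: the distal alkene of 1 is the more electron-rich, so the oxygen is placed without mercury. Demand: regioselective epoxidation and hydride opening at the less substituted epoxide carbon.

## Other disconnections considered

Alternative 1: Cut: C7–C8, C5–C6 and C4a–C5; ring A is removed and ring B kept as a chiral dihydropyran that already holds C2.
- Forward step: the dihydropyranyl methoxycarbene complex A1 (zerovalent chromium), alkyne A2 and one CO ligand combine in a Dötz benzannulation to chromanol A3. The carbene carbon becomes C8 (OMe), the CO carbon C5 (free OH), and the acetal-bearing alkyne carbon ends up at C6.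
- In favour: the mechanism writes the ring A pattern, the two hydroquinone oxygens emerge differentiated, and a formyl equivalent sits at C6 without aromatic substitution. On ring A regiocontrol this is better than the chosen plan, which relies on a bromination. The stereocentre is not at risk in the annulation, which equals the chosen plan after step 9.
- Against: C2 must first be made in a separate asymmetric sequence to a 2,2-disubstituted dihydropyran, then metalated and converted to A1 with stoichiometric chromium. A3 has a saturated C3–C4 bond, an alkene where the tertiary alcohol belongs and a methyl ether on O8. That leaves a dehydrogenation beside an oxidisable 4-methoxyphenol, a late Markovnikov hydration in the presence of the chromene alkene, and a methyl ether cleavage in the presence of the enone, besides acetal hydrolysis and the chalcone steps.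
- Comparison: mechanistically sound and convergent, but expected to be several steps longer than the fifteen used here, and it postpones the three hardest functional-group problems to the end.

Alternative 2: Cut: C4–C4a and O1–C2; all of ring B comes from hydroxyquinone A4 and the same enal 4.
- Forward step: condensation of the vinylogous acid A4 through its C3 with the enal carbonyl gives a 1-oxatriene, which closes by oxa-6π electrocyclisation to chromenequinone A5 under a chiral Brønsted acid.
- In favour: the best step and atom economy of the four. Every enal carbon is used, nothing is excised, C3=C4 arises directly, ring A needs no protecting groups, and the hydroquinone is one mild reduction away. On these points it is clearly better than the chosen plan.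
- Against: control of this ring closure by a chiral acid has no secure precedent on such a substrate. A5 is a pyran fused to a quinone, so reopening to the oxatriene costs no aromaticity and offers a racemisation path until the quinone is reduced. A4 is unstable, and the cinnamoyl group would then have to enter at C6 of a quinone or free hydroquinone in competition with C7.
- Comparison: if the asymmetric closure were reliable this would be the shorter synthesis. As a route to one enantiomer it carries more mechanistic risk than the aminocatalytic cascade, whose control element is of a well-studied kind.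

Alternative 3: Cut: the C3=C4 double bond only.
- Forward step: triene A6, an aryl ether of a methyl divinyl carbinol with an ortho vinyl group, undergoes ring-closing metathesis with a chiral molybdenum alkylidene that selects one of two enantiotopic vinyl groups, giving chromene A7.
- In favour: catalytic desymmetrising metathesis of such ethers is an established reaction class. The chromene alkene forms directly at the right oxidation level, with no dehydration or decarbonylation, and the stereocentre is created in a ring that cannot epimerise under the conditions. On directness of chromene formation it is better than the chosen plan; on catalytic stereocontrol it is its equal.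
- Against: A6 is a hindered, doubly allylic tertiary aryl ether, hard to make on an electron-rich arene and prone to sigmatropic rearrangement. The catalyst is air- and moisture-sensitive. A7 bears a vinyl group where the 4-hydroxy-4-methylpentyl chain must stand, so three carbons and the carbinol must be added by chemistry that spares C3=C4. The ring A methyl ethers remain a problem at the end.
- Comparison: similar in length or longer once the side chain is built, whereas the chosen plan brings the whole side chain in with the enal.

Key step: step 8

Assumption: the catalyst enantiomer is assigned by analogy with the known reaction of salicylaldehydes with β-methyl enals, which calls for the (S)-catalyst; if the sense proves opposite, the equally available (R)-catalyst takes its place.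

Design changes to the precursors, with the disconnection unchanged:
- The ring A oxygens are carried as methoxymethyl ethers, because methyl ethers could not be removed safely from the finished chalcone.
- The tertiary alcohol is carried as a triethylsilyl ether from step 4 on.
- The side chain is hydrated by epoxidation and hydride opening, avoiding mercury.
- C6 is acylated through a bromide and an aryllithium, which is shorter than formylation followed by a chalcone build-up.
- The skeletons needed no correction: in the lactol the C2 arm and the C4 oxygen are cis, as the bridge requires, and C2 has the target arrangement.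

## Steps

Step 1
Reactants: 1 geranyl acetate
Product: 2 6,7-epoxygeranyl acetate (racemic at the epoxide)
Conditions: mCPBA (1.05 equiv), NaHCO3, CH2Cl2, 0 °C
Reagents that add atoms: mCPBA (3-chloroperoxybenzoic acid), OOC(=O)c1cccc(Cl)c1
Why: Prilezhaev epoxidation; the 6,7-alkene is the more electron-rich because the 2,3-alkene is deactivated by the allylic acetate, so one equivalent of peracid should react there; the new stereocentre is racemic and is erased in step 2.

Step 2
Reactants: 2 6,7-epoxygeranyl acetate
Product: 3 (2E)-3,7-dimethyloct-2-ene-1,7-diol
Conditions: LiAlH4, THF, 0 °C to reflux; aqueous NaOH work-up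
Reagents that add atoms: none
Why: Hydride opens the trisubstituted epoxide by SN2 attack at the less substituted carbon C6, leaving the oxygen on C7 as the tertiary alcohol, and the same reagent cleaves the acetate; the isolated trisubstituted alkene is not reduced.

Step 3
Reactants: 3 (2E)-3,7-dimethyloct-2-ene-1,7-diol
Product: 4 (2E)-7-hydroxy-3,7-dimethyloct-2-enal
Conditions: activated MnO2 (excess), CH2Cl2, rt
Reagents that add atoms: none
Why: Heterogeneous MnO2 oxidises only the allylic alcohol; the tertiary alcohol cannot be oxidised and the E geometry should be retained.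

Step 4
Reactants: 4 (2E)-7-hydroxy-3,7-dimethyloct-2-enal
Product: 5 (2E)-3,7-dimethyl-7-[(triethylsilyl)oxy]oct-2-enal
Conditions: TESOTf, 2,6-lutidine, CH2Cl2, −78 °C
Reagents that add atoms: triethylsilyl trifluoromethanesulfonate (TESOTf), CC[Si](CC)(CC)OS(=O)(=O)C(F)(F)F
Why: Silylation of a tertiary alcohol with a silyl triflate and a hindered pyridine is fast at low temperature and should outrun any reaction of the enal; the ether prevents dehydration, O-sulfonylation and alkoxide formation in steps 8, 11 and 14 and falls in step 15 without an extra operation.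

Step 5
Reactants: 6 hydroquinone
Product: 8 1,4-bis(methoxymethoxy)benzene, via 4-(methoxymethoxy)phenol 7 (not isolated)
Conditions: MOMCl (solution prepared from CH2(OMe)2, AcCl, cat. ZnBr2), i-Pr2NEt, CH2Cl2, 0 °C to rt
Reagents that add atoms: chloromethyl methyl ether (MOMCl), COCCl
Why: Twofold O-alkylation of the phenols; methoxymethyl ethers tolerate organolithiums, amines and heat, direct the lithiation of step 6 and can be removed at the end without touching enone or alkene.

Step 6
Reactants: 8 1,4-bis(methoxymethoxy)benzene
Product: 11 2,5-bis(methoxymethoxy)phenol, via 2,5-bis(methoxymethoxy)phenyllithium 9 (not isolated), via dimethyl 2,5-bis(methoxymethoxy)phenylboronate 10 (not isolated)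
Conditions: n-BuLi, TMEDA, THF, 0 °C; B(OMe)3, −78 °C to rt; H2O2, aq. NaOH, 0 °C
Reagents that add atoms: hydrogen peroxide, OO
Why: Directed ortho-metalation next to an acetal oxygen (all four ring positions of 8 are equivalent), borylation and oxidative aryl shift from boron to oxygen give the phenol.

Step 7
Reactants: 11 2,5-bis(methoxymethoxy)phenol
Product: 13 2-hydroxy-3,6-bis(methoxymethoxy)benzaldehyde, via 2-(hydroxymethyl)-3,6-bis(methoxymethoxy)phenol 12 (not isolated)
Conditions: MgCl2, Et3N, (CH2O)n, MeCN, reflux
Reagents that add atoms: paraformaldehyde (formaldehyde), C=O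
Why: Magnesium-mediated ortho-formylation: the magnesium phenoxide delivers formaldehyde to the ortho carbon through a cyclic transition state and a second formaldehyde oxidises the benzylic alkoxide by hydride transfer; only one ortho position is open, so the aldehyde must enter between the hydroxyl and the C5 ether.

Step 8
Reactants: 13 2-hydroxy-3,6-bis(methoxymethoxy)benzaldehyde; 5 (2E)-3,7-dimethyl-7-[(triethylsilyl)oxy]oct-2-enal (1.5 equiv)
Product: 15 (2S,4S)-tricyclic chroman lactol (chroman C2 and C4 bridged by CH2–CH(OH)–O; anomeric carbon as a mixture), via hydroxy aldehyde 14 (not isolated)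
Conditions: (S)-2-{bis[3,5-bis(trifluoromethyl)phenyl](trimethylsilyloxy)methyl}pyrrolidine (20 mol %), PhCO2H (20 mol %), toluene, rt
Reagents that add atoms: none
Why: The amine condenses with 5 to an iminium ion that loses a γ-methyl proton; the dienamine adds with its terminal methylene to the aldehyde of 13 (vinylogous aldol, C3–C4) and restores a β,β-disubstituted iminium ion. The ortho phenol then adds to the β-carbon (6-exo-trig oxa-Michael, O1–C2) to close ring B, hydrolysis releases the catalyst and 14, and the C4 hydroxyl closes the second ring by 6-exo-trig addition to the aldehyde. The closest known reaction type is the diarylprolinol silyl ether-catalysed domino aldol/oxa-Michael reaction of salicylaldehydes with β-methyl enals to 2,2-disubstituted chroman lactols. C2 is set by the catalyst: by analogy with that reaction, the (S)-catalyst should give the target arrangement with the arm in the place of the later methyl. C4 follows from C2, because only the isomer with the C4 oxygen cis to the arm can form the bridged lactol and a reversible aldol step can feed material into it. The anomeric carbon forms as a mixture, which is immaterial since that carbon is removed in step 9. The step needs γ-selectivity through the methyl group (not through the chain methylene, and not α-attack, which would lead to a chromene-3-carbaldehyde) and ring closure faster than E/Z isomerisation of the iminium ion. The first is favoured by the less hindered methyl and the lactol trap, the second by intramolecular delivery of the phenol through a six-membered array.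

Step 9
Reactants: 15 (2S,4S)-tricyclic chroman lactol
Product: 16 (2S,4S)-5,8-bis(methoxymethoxy)-2-methyl-2-{4-methyl-4-[(triethylsilyl)oxy]pentyl}chroman-4-ol
Conditions: RhCl(PPh3)3 (1.1 equiv), toluene, 110 °C, argon
Reagents that add atoms: none
Why: Tsuji–Wilkinson decarbonylation: the lactol equilibrates with 14, whose formyl C–H adds to monovalent rhodium, CO de-inserts and C–H reductive elimination leaves the methyl group, the metal ending as RhCl(CO)(PPh3)2 (hence the stoichiometric amount). The alkyl–rhodium intermediate is neopentyl-like with no β-hydrogen, so no alkene can form; sugar lactols are known to react this way, and C2 and C4 are untouched.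

Step 10
Reactants: 16 (2S,4S)-chroman-4-ol
Product: 17 (2S,4S)-6-bromo-5,8-bis(methoxymethoxy)-2-methyl-2-{4-methyl-4-[(triethylsilyl)oxy]pentyl}chroman-4-ol
Conditions: NBS (1.0 equiv), MeCN, 0 °C, dark
Reagents that add atoms: N-bromosuccinimide (NBS), O=C1CCC(=O)N1Br
Why: Electrophilic aromatic bromination; C6 is para to the ring oxygen O1 and ortho to the C5 ether, whereas C7 is para only to a carbon substituent, so bromine should enter at C6; placing the step here avoids an alkene in the substrate and an aryl bromide in the rhodium step.

Step 11
Reactants: 17 (2S,4S)-6-bromochroman-4-ol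
Product: 19 (2S)-6-bromo-5,8-bis(methoxymethoxy)-2-methyl-2-{4-methyl-4-[(triethylsilyl)oxy]pentyl}-2H-chromene, via C4 mesylate 18 (not isolated)
Conditions: MsCl, Et3N (excess), CH2Cl2, 0 °C to rt
Reagents that add atoms: none
Why: Dehydration through the mesylate: only the secondary alcohol is free, and the benzylic C4–O bond, flanked by two oxygen-bearing ring carbons, should ionise or eliminate with the amine at room temperature to give C3=C4; C4 ceases to be a stereocentre and C2 is not involved.

Step 12
Reactants: 20 4-hydroxybenzaldehyde
Product: 21 4-(methoxymethoxy)benzaldehyde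
Conditions: MOMCl, i-Pr2NEt, CH2Cl2, 0 °C to rt
Reagents that add atoms: chloromethyl methyl ether (MOMCl), COCCl
Why: O-Alkylation of the phenol; the ether must survive the aryllithium of step 14 and falls with the others in step 15.

Step 13
Reactants: 21 4-(methoxymethoxy)benzaldehyde; 22 diethyl {2-[methoxy(methyl)amino]-2-oxoethyl}phosphonate
Product: 24 (2E)-N-methoxy-3-[4-(methoxymethoxy)phenyl]-N-methylprop-2-enamide, via sodium phosphonate carbanion 23 (not isolated)
Conditions: NaH, THF, 0 °C to rt
Reagents that add atoms: none
Why: Horner–Wadsworth–Emmons olefination; the stabilised phosphonate anion should give the E-alkene.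

Step 14
Reactants: 19 (2S)-6-bromochromene; 24 (2E)-N-methoxy-N-methyl cinnamamide
Product: 27 (2E)-1-[(2S)-5,8-bis(methoxymethoxy)-2-methyl-2-{4-methyl-4-[(triethylsilyl)oxy]pentyl}-2H-chromen-6-yl]-3-[4-(methoxymethoxy)phenyl]prop-2-en-1-one, via C6 aryllithium 25 (not isolated), via lithium hemiaminal adduct 26 (not isolated)
Conditions: n-BuLi, THF, −78 °C; then 24, −78 to −40 °C; AcOH quench at −78 °C
Reagents that add atoms: none
Why: Bromine–lithium exchange is faster than any deprotonation at −78 °C and gives a C6 aryllithium chelated by the C5 ether; carbonyl addition to the Weinreb amide gives a chelated tetrahedral intermediate that cannot collapse before the quench, so no second addition occurs and the E-enone is released on acidic work-up (Weinreb ketone synthesis).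

Step 15
Reactants: 27 protected chalcone
Product: 28 (2E)-1-[(2S)-5,8-dihydroxy-2-(4-hydroxy-4-methylpentyl)-2-methyl-2H-chromen-6-yl]-3-(4-hydroxyphenyl)prop-2-en-1-one
Conditions: HCl (ca. 1 M) in MeOH–THF, 0 °C to rt, argon, dark
Reagents that add atoms: none
Why: Acid-catalysed acetal exchange removes the three methoxymethyl groups as dimethoxymethane and the same medium solvolyses the silyl ether; dilute methanolic HCl at or below room temperature is the usual end-game for methoxymethyl-protected 2′-hydroxychalcones and chromenes and is too weak to ionise the unstabilised tertiary carbinol, while exclusion of air and light protects the hydroquinone and the C2 configuration.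

## Compound list

1 | geranyl acetate, (2E)-3,7-dimethylocta-2,6-dien-1-yl acetate | CC(C)=CCC/C(C)=C/COC(C)=O | starting material
2 | 6,7-epoxygeranyl acetate, (2E)-5-(3,3-dimethyloxiran-2-yl)-3-methylpent-2-en-1-yl acetate (racemic) | CC1(C)OC1CC/C(C)=C/COC(C)=O | intermediate
3 | (2E)-3,7-dimethyloct-2-ene-1,7-diol | CC(C)(O)CCC/C(C)=C/CO | intermediate
4 | (2E)-7-hydroxy-3,7-dimethyloct-2-enal | CC(C)(O)CCC/C(C)=C/C=O | intermediate
5 | (2E)-3,7-dimethyl-7-[(triethylsilyl)oxy]oct-2-enal | CC[Si](CC)(CC)OC(C)(C)CCC/C(C)=C/C=O | intermediate
6 | hydroquinone | Oc1ccc(O)cc1 | starting material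
7 | 4-(methoxymethoxy)phenol | COCOc1ccc(O)cc1 | intermediate (not isolated)
8 | 1,4-bis(methoxymethoxy)benzene | COCOc1ccc(OCOC)cc1 | intermediate
9 | [2,5-bis(methoxymethoxy)phenyl]lithium | [Li]c1cc(OCOC)ccc1OCOC | intermediate (not isolated)
10 | dimethyl [2,5-bis(methoxymethoxy)phenyl]boronate | COB(OC)c1cc(OCOC)ccc1OCOC | intermediate (not isolated)
11 | 2,5-bis(methoxymethoxy)phenol | Oc1cc(OCOC)ccc1OCOC | intermediate
12 | 2-(hydroxymethyl)-3,6-bis(methoxymethoxy)phenol (present as its magnesium salt) | OCc1c(O)c(OCOC)ccc1OCOC | intermediate (not isolated)
13 | 2-hydroxy-3,6-bis(methoxymethoxy)benzaldehyde | O=Cc1c(O)c(OCOC)ccc1OCOC | intermediate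
14 | 2-[(2S,4S)-4-hydroxy-5,8-bis(methoxymethoxy)-2-{4-methyl-4-[(triethylsilyl)oxy]pentyl}chroman-2-yl]acetaldehyde | CC[Si](CC)(CC)OC(C)(C)CCC[C@@]1(CC=O)C[C@H](O)c2c(OCOC)ccc(OCOC)c2O1 | intermediate (not isolated)
15 | (2S,4S)-tricyclic lactol of 14 (C2 and C4 of the chroman bridged by CH2–CH(OH)–O, anomeric carbon as a mixture) | CC[Si](CC)(CC)OC(C)(C)CCC[C@@]12CC(O)O[C@@H](C1)c3c(OCOC)ccc(OCOC)c3O2 | intermediate
16 | (2S,4S)-5,8-bis(methoxymethoxy)-2-methyl-2-{4-methyl-4-[(triethylsilyl)oxy]pentyl}chroman-4-ol | CC[Si](CC)(CC)OC(C)(C)CCC[C@@]1(C)C[C@H](O)c2c(OCOC)ccc(OCOC)c2O1 | intermediate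
17 | (2S,4S)-6-bromo-5,8-bis(methoxymethoxy)-2-methyl-2-{4-methyl-4-[(triethylsilyl)oxy]pentyl}chroman-4-ol | CC[Si](CC)(CC)OC(C)(C)CCC[C@@]1(C)C[C@H](O)c2c(OCOC)c(Br)cc(OCOC)c2O1 | intermediate
18 | (2S,4S)-6-bromo-5,8-bis(methoxymethoxy)-2-methyl-2-{4-methyl-4-[(triethylsilyl)oxy]pentyl}chroman-4-yl methanesulfonate | CC[Si](CC)(CC)OC(C)(C)CCC[C@@]1(C)C[C@H](OS(C)(=O)=O)c2c(OCOC)c(Br)cc(OCOC)c2O1 | intermediate (not isolated)
19 | (2S)-6-bromo-5,8-bis(methoxymethoxy)-2-methyl-2-{4-methyl-4-[(triethylsilyl)oxy]pentyl}-2H-chromene | CC[Si](CC)(CC)OC(C)(C)CCC[C@@]1(C)C=Cc2c(OCOC)c(Br)cc(OCOC)c2O1 | intermediate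
20 | 4-hydroxybenzaldehyde | O=Cc1ccc(O)cc1 | starting material
21 | 4-(methoxymethoxy)benzaldehyde | COCOc1ccc(C=O)cc1 | intermediate
22 | diethyl {2-[methoxy(methyl)amino]-2-oxoethyl}phosphonate | CCOP(=O)(OCC)CC(=O)N(C)OC | starting material
23 | sodium salt of the carbanion of 22 | [Na+].CCOP(=O)(OCC)[CH-]C(=O)N(C)OC | intermediate (not isolated)
24 | (2E)-N-methoxy-3-[4-(methoxymethoxy)phenyl]-N-methylprop-2-enamide | CON(C)C(=O)/C=C/c1ccc(OCOC)cc1 | intermediate
25 | [(2S)-5,8-bis(methoxymethoxy)-2-methyl-2-{4-methyl-4-[(triethylsilyl)oxy]pentyl}-2H-chromen-6-yl]lithium | CC[Si](CC)(CC)OC(C)(C)CCC[C@@]1(C)C=Cc2c(OCOC)c([Li])cc(OCOC)c2O1 | intermediate (not isolated)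
26 | lithium alkoxide of the tetrahedral adduct of 25 and 24 (carbinol carbon as a mixture) | CC[Si](CC)(CC)OC(C)(C)CCC[C@@]1(C)C=Cc2c(OCOC)c(C(O[Li])(/C=C/c3ccc(OCOC)cc3)N(C)OC)cc(OCOC)c2O1 | intermediate (not isolated)
27 | (2E)-1-[(2S)-5,8-bis(methoxymethoxy)-2-methyl-2-{4-methyl-4-[(triethylsilyl)oxy]pentyl}-2H-chromen-6-yl]-3-[4-(methoxymethoxy)phenyl]prop-2-en-1-one | CC[Si](CC)(CC)OC(C)(C)CCC[C@@]1(C)C=Cc2c(OCOC)c(C(=O)/C=C/c3ccc(OCOC)cc3)cc(OCOC)c2O1 | intermediate
28 | (2E)-1-[(2S)-5,8-dihydroxy-2-(4-hydroxy-4-methylpentyl)-2-methyl-2H-chromen-6-yl]-3-(4-hydroxyphenyl)prop-2-en-1-one (CNP0322520.1) | CC(C)(O)CCC[C@@]1(C)C=Cc2c(O)c(C(=O)/C=C/c3ccc(O)cc3)cc(O)c2O1 | target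

## Step count and risks

Total: 15 steps. Longest linear sequence: 10 steps (1, 2, 3, 4, 8, 9, 10, 11, 14, 15); the aldehyde branch (5–7) and the amide branch (12, 13) are shorter.

**Step 8 (key step).**
- Risk: insufficient face selectivity in the oxa-Michael closure if E/Z equilibration of the β,β-disubstituted iminium ion competes with ring closure; and slow vinylogous aldol addition to the hindered, electron-rich aldehyde, letting self-condensation of the enal take over.
- Fallback, from 11 and 5, returning at 19: phenol 11 is brominated para to its hydroxyl (NBS, MeCN, 0 °C) to 4-bromo-2,5-bis(methoxymethoxy)phenol F1. Condensation of F1 with 5 under PhB(OH)2 and a carboxylic acid in hot toluene should give the racemic 6-bromochromene F2 in one operation (ortho C-alkylation through the aryl borate, loss of water to the o-quinone methide, oxa-6π closure). Here the enal carbonyl carbon becomes C4 and no decarbonylation is needed. Separation on a chiral stationary phase gives 19 and its (2R)-enantiomer F3. Catalytic stereocontrol is given up for resolution, at the cost of half the material.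

**Step 9.**
- Risk: slow CO extrusion (little open aldehyde 14, hindered formyl group), which leaves time at 110 °C for retro-oxa-Michael opening of the β-aryloxy aldehyde and thus erosion of C2 configuration, or thermal loss of water at C4.
- Fallback, from 15, returning at 19: oxidation of the lactol (TEMPO, PhI(OAc)2, CH2Cl2) to the bridged (2S,4S)-lactone F4, then bromination at C6 (NBS, MeCN, 0 °C) to the 6-bromo lactone F5. Acid-induced ionisation of the benzylic lactone C4–O bond with loss of H3 (PPTS, toluene, 80 °C) gives [(2R)-6-bromo-5,8-bis(methoxymethoxy)-2-{4-methyl-4-[(triethylsilyl)oxy]pentyl}-2H-chromen-2-yl]acetic acid F6. Coupling with N-hydroxypyridine-2-thione (DCC, CH2Cl2, dark) gives the O-acyl thiohydroxamate F7, and Barton decarboxylation (visible light, t-BuSH) gives 19. The carbon is removed as CO2 rather than CO and the dehydration is merged into the sequence.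

**Step 14.**
- Risk: conjugate addition of the aryllithium to the cinnamoyl amide competing with carbonyl addition, or addition of the released N,O-dimethylhydroxylamine to the enone during work-up.
- Fallback, from 19 and 21, returning at 27: aryllithium 25 is quenched with N-methoxy-N-methylacetamide to 1-[(2S)-5,8-bis(methoxymethoxy)-2-methyl-2-{4-methyl-4-[(triethylsilyl)oxy]pentyl}-2H-chromen-6-yl]ethan-1-one F8. Claisen–Schmidt condensation of F8 with 21 (KOH, EtOH, rt) gives 27.

**Step 15.**
- Risk: acid-promoted side reactions overtaking the slower cleavage of the C8 and C4′ acetals, namely closure of the freed C5 phenol onto the enone (flavanone-type cyclisation), solvolysis at the tertiary carbinol, or decomposition of the chromene.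
- Fallback, from 27, returning at 28: non-protic cleavage with TMSOTf and 2,2′-bipyridyl in MeCN (0 °C to rt) converts the three aryl methoxymethyl ethers into aryl trimethylsilyl ethers, giving the tris(trimethylsilyl) ether F9. HF·pyridine in THF at 0 °C then removes all four silyl groups to give 28.

**Step 7.**
- Risk: incomplete ortho-hydroxymethylation at a carbon flanked by two oxygen substituents.
- Fallback, from 11, returning at 13: protection of the phenol with 3,4-dihydro-2H-pyran (cat. PPTS, CH2Cl2) gives 2-[2,5-bis(methoxymethoxy)phenoxy]oxane F10. Lithiation between the two acetal oxygens (n-BuLi, THF, 0 °C) and quench with DMF gives 3,6-bis(methoxymethoxy)-2-(oxan-2-yloxy)benzaldehyde F11. Selective removal of the more labile tetrahydropyranyl group (PPTS, EtOH, 40 °C) gives 13.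

## Further compounds

F1 | step 8 | 4-bromo-2,5-bis(methoxymethoxy)phenol | Oc1cc(OCOC)c(Br)cc1OCOC
F2 | step 8 | racemic 6-bromo-5,8-bis(methoxymethoxy)-2-methyl-2-{4-methyl-4-[(triethylsilyl)oxy]pentyl}-2H-chromene | CC[Si](CC)(CC)OC(C)(C)CCCC1(C)C=Cc2c(OCOC)c(Br)cc(OCOC)c2O1
F3 | step 8 | (2R)-6-bromo-5,8-bis(methoxymethoxy)-2-methyl-2-{4-methyl-4-[(triethylsilyl)oxy]pentyl}-2H-chromene | CC[Si](CC)(CC)OC(C)(C)CCC[C@]1(C)C=Cc2c(OCOC)c(Br)cc(OCOC)c2O1
F4 | step 9 | (2S,4S)-bridged lactone (C2 and C4 of the chroman joined by CH2–C(=O)–O) | CC[Si](CC)(CC)OC(C)(C)CCC[C@@]12CC(=O)O[C@@H](C1)c3c(OCOC)ccc(OCOC)c3O2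
F5 | step 9 | (2S,4S)-6-bromo bridged lactone | CC[Si](CC)(CC)OC(C)(C)CCC[C@@]12CC(=O)O[C@@H](C1)c3c(OCOC)c(Br)cc(OCOC)c3O2
F6 | step 9 | [(2R)-6-bromo-5,8-bis(methoxymethoxy)-2-{4-methyl-4-[(triethylsilyl)oxy]pentyl}-2H-chromen-2-yl]acetic acid | CC[Si](CC)(CC)OC(C)(C)CCC[C@@]1(CC(=O)O)C=Cc2c(OCOC)c(Br)cc(OCOC)c2O1
F7 | step 9 | 2-thioxopyridin-1(2H)-yl [(2R)-6-bromo-5,8-bis(methoxymethoxy)-2-{4-methyl-4-[(triethylsilyl)oxy]pentyl}-2H-chromen-2-yl]acetate | CC[Si](CC)(CC)OC(C)(C)CCC[C@@]1(CC(=O)On3ccccc3=S)C=Cc2c(OCOC)c(Br)cc(OCOC)c2O1
F8 | step 14 | 1-[(2S)-5,8-bis(methoxymethoxy)-2-methyl-2-{4-methyl-4-[(triethylsilyl)oxy]pentyl}-2H-chromen-6-yl]ethan-1-one | CC[Si](CC)(CC)OC(C)(C)CCC[C@@]1(C)C=Cc2c(OCOC)c(C(C)=O)cc(OCOC)c2O1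
F9 | step 15 | (2E)-1-[(2S)-2-methyl-2-{4-methyl-4-[(triethylsilyl)oxy]pentyl}-5,8-bis[(trimethylsilyl)oxy]-2H-chromen-6-yl]-3-{4-[(trimethylsilyl)oxy]phenyl}prop-2-en-1-one | CC[Si](CC)(CC)OC(C)(C)CCC[C@@]1(C)C=Cc2c(O[Si](C)(C)C)c(C(=O)/C=C/c3ccc(O[Si](C)(C)C)cc3)cc(O[Si](C)(C)C)c2O1
F10 | step 7 | 2-[2,5-bis(methoxymethoxy)phenoxy]oxane | COCOc1ccc(OCOC)c(OC2CCCCO2)c1
F11 | step 7 | 3,6-bis(methoxymethoxy)-2-(oxan-2-yloxy)benzaldehyde | O=Cc1c(OC2CCCCO2)c(OCOC)ccc1OCOC
A1 | alternative 1 | pentacarbonyl{methoxy[(2S)-2-methyl-2-(4-methylpent-3-en-1-yl)-3,4-dihydro-2H-pyran-6-yl]methylidene}chromium | CC(C)=CCC[C@@]1(C)CCC=C(O1)C(OC)=[Cr](=C=O)(=C=O)(=C=O)(=C=O)=C=O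
A2 | alternative 1 | 3,3-diethoxyprop-1-yne | C#CC(OCC)OCC
A3 | alternative 1 | (2S)-6-(diethoxymethyl)-8-methoxy-2-methyl-2-(4-methylpent-3-en-1-yl)chroman-5-ol | CC(C)=CCC[C@@]1(C)CCc2c(O)c(C(OCC)OCC)cc(OC)c2O1
A4 | alternative 2 | 2-hydroxy-1,4-benzoquinone | O=C1C=CC(=O)C(O)=C1
A5 | alternative 2 | (2S)-2-(4-hydroxy-4-methylpentyl)-2-methyl-2H-chromene-5,8-dione | CC(C)(O)CCC[C@@]1(C)C=CC2=C(O1)C(=O)C=CC2=O
A6 | alternative 3 | 1,4-dimethoxy-2-[(3-methylpenta-1,4-dien-3-yl)oxy]-3-vinylbenzene | C=CC(C)(C=C)Oc1c(OC)ccc(OC)c1C=C
A7 | alternative 3 | (2S)-5,8-dimethoxy-2-methyl-2-vinyl-2H-chromene | C=C[C@@]1(C)C=Cc2c(OC)ccc(OC)c2O1
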